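**Retrosynthetic overview**

- The target has five benzene rings (A to E) joined by four diaryl ether bonds and no stereocentre. The last disconnections are global O-demethylation and the ring B–O–ring C ether, made by CuI-catalysed coupling of a ring AB phenol with a ring CDE aryl bromide.
- The strategy rests on ring A, with its ring carbons numbered 1 to 6. The ether-bearing ring carbon 4 lies between the hydroxyl-bearing ring carbons 3 and 5, and the third hydroxyl sits on ring carbon 1. Ring A is therefore the tris-enol of a 2-aryloxycyclohexane-1,3,5-trione.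
- Ring A is closed from an open chain by forming the bond between ring carbons 4 and 3 in a Claisen cyclisation of a 6-aryloxy-3,5-dioxohexanoate. The ether bond at ring carbon 4 is made beforehand by O-alkylation of a ring B phenol. The chain is made by acylating the acetoacetate dianion with an aryloxyacetic Weinreb amide, used in place of a methyl ester so that the acylation stops at the diketo ester.
- Ring CDE bromide: D–O–E by CuI-catalysed coupling of an ortho-bromobenzaldehyde, C–O–D by SNAr on an ortho-fluorobenzaldehyde; each formyl group is then converted into an oxygen substituent by Dakin-type oxidation.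
- Order of ring formation: ring A is the only ring built (step 5); rings B, C, D and E are bought as benzene rings.

Key step: step 5

Remark on the chemistry: every hydroxyl is carried as a methyl ether, except the one ring B oxygen that must be freed for the ring B–ring C coupling, which is a benzyl ether; the free polyphenols are handled under argon.

**Route**

Step 1
Reactants: 1 2-hydroxy-4,6-dimethoxybenzaldehyde; 2 2-chloro-N-methoxy-N-methylacetamide
Product: 3 2-(2-formyl-3,5-dimethoxyphenoxy)-N-methoxy-N-methylacetamide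
Conditions: K2CO3, NaI (cat.), DMF, 60 °C
Reagents that add atoms: none
Why: Williamson ether synthesis, in which the phenoxide of 1 displaces the halide of the α-chloro amide (iodide-catalysed SN2), so the future ether bond at ring carbon 4 of ring A is made by alkylation and not by aryl C–O coupling.

Step 2
Reactants: 3 2-(2-formyl-3,5-dimethoxyphenoxy)-N-methoxy-N-methylacetamide
Product: 5 2-(2-hydroxy-3,5-dimethoxyphenoxy)-N-methoxy-N-methylacetamide, via aryl formate 4 (not isolated)
Conditions: mCPBA, CH2Cl2, 0 °C to rt; then Et3N, MeOH, rt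
Reagents that add atoms: mCPBA, O=C(OO)c1cccc(Cl)c1
Why: Baeyer–Villiger (Dakin-type) oxidation, in which the electron-rich trioxygenated aryl group migrates in the Criegee adduct in preference to hydride, followed by mild methanolysis of the formate.

Step 3
Reactants: 5 2-(2-hydroxy-3,5-dimethoxyphenoxy)-N-methoxy-N-methylacetamide
Product: 6 2-[2-(benzyloxy)-3,5-dimethoxyphenoxy]-N-methoxy-N-methylacetamide
Conditions: BnBr, K2CO3, DMF, rt
Reagents that add atoms: benzyl bromide, BrCc1ccccc1
Why: Williamson benzylation of the phenoxide, which installs the one ring B protecting group that can later be removed without touching methyl ethers.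

Step 4
Reactants: 6 2-[2-(benzyloxy)-3,5-dimethoxyphenoxy]-N-methoxy-N-methylacetamide; 7 methyl acetoacetate
Product: 8 methyl 6-[2-(benzyloxy)-3,5-dimethoxyphenoxy]-3,5-dioxohexanoate
Conditions: 7 (1.5 equiv), NaH then n-BuLi, THF, 0 °C; add 6, −78 to 0 °C; then 1 M HCl
Reagents that add atoms: none
Why: Acylation of the γ-carbon of the acetoacetate dianion by a Weinreb amide, whose chelated tetrahedral adduct collapses only on work-up, so the 3,5-diketo ester should form without over-addition.

Step 5
Reactants: 8 methyl 6-[2-(benzyloxy)-3,5-dimethoxyphenoxy]-3,5-dioxohexanoate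
Product: 10 2-[2-(benzyloxy)-3,5-dimethoxyphenoxy]benzene-1,3,5-triol, via 2-aryloxycyclohexane-1,3,5-trione 9 (not isolated)
Conditions: NaH (4 equiv), THF, 0 °C to reflux, argon; then 1 M HCl, 0 °C
Reagents that add atoms: none
Why: Excess hydride converts the β,δ-diketo ester into its sodium polyenolate, and proton exchange through the methoxide that is released populates the carbanion at chain carbon 6, which is acidified by the ketone at chain carbon 5 and by the aryloxy group; this carbon adds to the ester carbonyl at chain carbon 1 and methoxide is expelled, forming the bond between ring carbons 4 and 3 of ring A. The closest known reaction type is the Claisen (Dieckmann-type) cyclisation of 3,5-dioxoalkanoate esters to phloroglucinols, the laboratory counterpart of the polyketide route to phloroglucinol. Ring A closes in a 6-(enolendo)-exo-trig mode, the enolate double bond between chain carbons 5 and 6 lying inside the forming ring, and trione 9 should tautomerise at once to the aromatic triol, whose phenoxide makes the closure irreversible. No stereocentre is formed. The selectivity needed is C-acylation at chain carbon 6 over O-acylation by the enolate oxygen at chain carbon 5, which would give a 4-hydroxy-2-pyrone; chain carbon 4 could only close a four-membered ring and chain carbon 2 is bonded to the ester carbon itself, so neither competes, and the strongly basic aprotic medium together with the irreversible aromatisation should drain the equilibrating enolates through the carbon pathway.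

Step 6
Reactants: 10 2-[2-(benzyloxy)-3,5-dimethoxyphenoxy]benzene-1,3,5-triol
Product: 11 2-[2-(benzyloxy)-3,5-dimethoxyphenoxy]-1,3,5-trimethoxybenzene
Conditions: Me2SO4, K2CO3, acetone, reflux, argon
Reagents that add atoms: dimethyl sulfate, COS(=O)(=O)OC
Why: Exhaustive Williamson O-methylation with the hard electrophile dimethyl sulfate, conditions under which phloroglucinols are alkylated on oxygen and not on carbon.

Step 7
Reactants: 11 2-[2-(benzyloxy)-3,5-dimethoxyphenoxy]-1,3,5-trimethoxybenzene
Product: 12 2,4-dimethoxy-6-(2,4,6-trimethoxyphenoxy)phenol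
Conditions: H2 (1 atm), Pd/C, EtOAc–MeOH, rt
Reagents that add atoms: none
Why: Catalytic hydrogenolysis of the benzyl ether over Pd/C frees the single ring B hydroxyl and leaves methyl and diaryl ethers untouched.

Step 8
Reactants: 13 2-bromo-3,4,5-trimethoxybenzaldehyde; 14 3,4,5-trimethoxyphenol
Product: 15 3,4,5-trimethoxy-2-(3,4,5-trimethoxyphenoxy)benzaldehyde
Conditions: CuI (10 mol%), picolinic acid (20 mol%), K3PO4, DMSO, 90 °C
Reagents that add atoms: none
Why: Ullmann-type diaryl ether synthesis under CuI catalysis, in which the ortho-formyl group activates the flanked C–Br bond towards the phenoxide of an unhindered, electron-rich phenol.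

Step 9
Reactants: 15 3,4,5-trimethoxy-2-(3,4,5-trimethoxyphenoxy)benzaldehyde
Product: 17 3,4,5-trimethoxy-2-(3,4,5-trimethoxyphenoxy)phenol, via aryl formate 16 (not isolated)
Conditions: mCPBA, CH2Cl2, 0 °C to rt; then Et3N, MeOH, rt
Reagents that add atoms: mCPBA, O=C(OO)c1cccc(Cl)c1
Why: Baeyer–Villiger (Dakin-type) oxidation with migration of the electron-rich aryl group bearing ortho-aryloxy and para-methoxy donors, then methanolysis of the formate to the ring D phenol.

Step 10
Reactants: 18 4-bromo-2,6-difluorobenzaldehyde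
Product: 19 4-bromo-2-fluoro-6-methoxybenzaldehyde
Conditions: NaOMe (1.05 equiv), MeOH, 0 °C to rt
Reagents that add atoms: sodium methoxide, [Na+].[O-]C
Why: Nucleophilic aromatic substitution (SNAr) of one of the two equivalent fluorides ortho to the formyl group, after which the new methoxy group slows a second substitution.

Step 11
Reactants: 17 3,4,5-trimethoxy-2-(3,4,5-trimethoxyphenoxy)phenol; 19 4-bromo-2-fluoro-6-methoxybenzaldehyde
Product: 20 4-bromo-2-methoxy-6-[3,4,5-trimethoxy-2-(3,4,5-trimethoxyphenoxy)phenoxy]benzaldehyde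
Conditions: Cs2CO3, DMSO, 90 °C
Reagents that add atoms: none
Why: SNAr of the remaining ortho-fluoride by the phenoxide of 17 through a Meisenheimer adduct stabilised by the formyl group; with no transition metal present the aryl bromide needed for step 14 should survive.

Step 12
Reactants: 20 4-bromo-2-methoxy-6-[3,4,5-trimethoxy-2-(3,4,5-trimethoxyphenoxy)phenoxy]benzaldehyde
Product: 22 4-bromo-2-methoxy-6-[3,4,5-trimethoxy-2-(3,4,5-trimethoxyphenoxy)phenoxy]phenol, via aryl formate 21 (not isolated)
Conditions: mCPBA, CH2Cl2, 0 °C to rt; then Et3N, MeOH, rt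
Reagents that add atoms: mCPBA, O=C(OO)c1cccc(Cl)c1
Why: Baeyer–Villiger (Dakin-type) oxidation of a 2,6-dioxygenated benzaldehyde, in which aryl migration and formate methanolysis turn the activating formyl group into the ring C oxygen that lies between the methoxy group and the ring D ether.

Step 13
Reactants: 22 4-bromo-2-methoxy-6-[3,4,5-trimethoxy-2-(3,4,5-trimethoxyphenoxy)phenoxy]phenol
Product: 23 5-bromo-1,2-dimethoxy-3-[3,4,5-trimethoxy-2-(3,4,5-trimethoxyphenoxy)phenoxy]benzene
Conditions: MeI, K2CO3, DMF, rt
Reagents that add atoms: iodomethane, CI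
Why: Williamson methylation of the phenoxide completes the ring CDE aryl bromide.

Step 14
Reactants: 12 2,4-dimethoxy-6-(2,4,6-trimethoxyphenoxy)phenol; 23 5-bromo-1,2-dimethoxy-3-[3,4,5-trimethoxy-2-(3,4,5-trimethoxyphenoxy)phenoxy]benzene
Product: 24 1-[2,4-dimethoxy-6-(2,4,6-trimethoxyphenoxy)phenoxy]-3,4-dimethoxy-5-[3,4,5-trimethoxy-2-(3,4,5-trimethoxyphenoxy)phenoxy]benzene
Conditions: CuI (20 mol%), picolinic acid (40 mol%), K3PO4, DMSO, 100 °C, argon
Reagents that add atoms: none
Why: Ullmann-type C–O coupling under CuI catalysis with the favourable polarity, the doubly ortho-substituted but electron-rich phenol 12 entering as the phenoxide and the bromide 23 offering a C–Br carbon flanked by two hydrogens.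

Step 15
Reactants: 24 1-[2,4-dimethoxy-6-(2,4,6-trimethoxyphenoxy)phenoxy]-3,4-dimethoxy-5-[3,4,5-trimethoxy-2-(3,4,5-trimethoxyphenoxy)phenoxy]benzene
Product: 25 pseudopentafuhalol D
Conditions: BBr3 (excess), CH2Cl2, −78 °C to rt, argon; then H2O, 0 °C
Reagents that add atoms: none
Why: Lewis acid-mediated cleavage of aryl methyl ethers, in which each ether oxygen binds BBr3, bromide attacks the methyl group (SN2) and hydrolysis of the aryl borates should give the thirteen phenols, while the diaryl ether bonds are inert.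

**Compound list**

1 | 2-hydroxy-4,6-dimethoxybenzaldehyde | COc1cc(O)c(C=O)c(OC)c1 | starting material
2 | 2-chloro-N-methoxy-N-methylacetamide | CON(C)C(=O)CCl | starting material
3 | 2-(2-formyl-3,5-dimethoxyphenoxy)-N-methoxy-N-methylacetamide | CON(C)C(=O)COc1cc(OC)cc(OC)c1C=O | intermediate
4 | 2-[2-(formyloxy)-3,5-dimethoxyphenoxy]-N-methoxy-N-methylacetamide | CON(C)C(=O)COc1cc(OC)cc(OC)c1OC=O | intermediate
5 | 2-(2-hydroxy-3,5-dimethoxyphenoxy)-N-methoxy-N-methylacetamide | CON(C)C(=O)COc1cc(OC)cc(OC)c1O | intermediate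
6 | 2-[2-(benzyloxy)-3,5-dimethoxyphenoxy]-N-methoxy-N-methylacetamide | CON(C)C(=O)COc1cc(OC)cc(OC)c1OCc1ccccc1 | intermediate
7 | methyl acetoacetate | COC(=O)CC(C)=O | starting material
8 | methyl 6-[2-(benzyloxy)-3,5-dimethoxyphenoxy]-3,5-dioxohexanoate | COC(=O)CC(=O)CC(=O)COc1cc(OC)cc(OC)c1OCc1ccccc1 | intermediate
9 | 2-[2-(benzyloxy)-3,5-dimethoxyphenoxy]cyclohexane-1,3,5-trione | O=C1CC(=O)C(Oc2cc(OC)cc(OC)c2OCc2ccccc2)C(=O)C1 | intermediate
10 | 2-[2-(benzyloxy)-3,5-dimethoxyphenoxy]benzene-1,3,5-triol | Oc1cc(O)c(Oc2cc(OC)cc(OC)c2OCc2ccccc2)c(O)c1 | intermediate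
11 | 2-[2-(benzyloxy)-3,5-dimethoxyphenoxy]-1,3,5-trimethoxybenzene | COc1cc(OC)c(Oc2cc(OC)cc(OC)c2OCc2ccccc2)c(OC)c1 | intermediate
12 | 2,4-dimethoxy-6-(2,4,6-trimethoxyphenoxy)phenol | COc1cc(OC)c(Oc2cc(OC)cc(OC)c2O)c(OC)c1 | intermediate
13 | 2-bromo-3,4,5-trimethoxybenzaldehyde | COc1cc(C=O)c(Br)c(OC)c1OC | starting material
14 | 3,4,5-trimethoxyphenol | COc1cc(O)cc(OC)c1OC | starting material
15 | 3,4,5-trimethoxy-2-(3,4,5-trimethoxyphenoxy)benzaldehyde | COc1cc(C=O)c(Oc2cc(OC)c(OC)c(OC)c2)c(OC)c1OC | intermediate
16 | 3,4,5-trimethoxy-2-(3,4,5-trimethoxyphenoxy)phenyl formate | COc1cc(OC=O)c(Oc2cc(OC)c(OC)c(OC)c2)c(OC)c1OC | intermediate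
17 | 3,4,5-trimethoxy-2-(3,4,5-trimethoxyphenoxy)phenol | COc1cc(O)c(Oc2cc(OC)c(OC)c(OC)c2)c(OC)c1OC | intermediate
18 | 4-bromo-2,6-difluorobenzaldehyde | O=Cc1c(F)cc(Br)cc1F | starting material
19 | 4-bromo-2-fluoro-6-methoxybenzaldehyde | COc1cc(Br)cc(F)c1C=O | intermediate
20 | 4-bromo-2-methoxy-6-[3,4,5-trimethoxy-2-(3,4,5-trimethoxyphenoxy)phenoxy]benzaldehyde | COc1cc(Br)cc(Oc2cc(OC)c(OC)c(OC)c2Oc2cc(OC)c(OC)c(OC)c2)c1C=O | intermediate
21 | 4-bromo-2-methoxy-6-[3,4,5-trimethoxy-2-(3,4,5-trimethoxyphenoxy)phenoxy]phenyl formate | COc1cc(Br)cc(Oc2cc(OC)c(OC)c(OC)c2Oc2cc(OC)c(OC)c(OC)c2)c1OC=O | intermediate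
22 | 4-bromo-2-methoxy-6-[3,4,5-trimethoxy-2-(3,4,5-trimethoxyphenoxy)phenoxy]phenol | COc1cc(Br)cc(Oc2cc(OC)c(OC)c(OC)c2Oc2cc(OC)c(OC)c(OC)c2)c1O | intermediate
23 | 5-bromo-1,2-dimethoxy-3-[3,4,5-trimethoxy-2-(3,4,5-trimethoxyphenoxy)phenoxy]benzene | COc1cc(Br)cc(Oc2cc(OC)c(OC)c(OC)c2Oc2cc(OC)c(OC)c(OC)c2)c1OC | intermediate
24 | 1-[2,4-dimethoxy-6-(2,4,6-trimethoxyphenoxy)phenoxy]-3,4-dimethoxy-5-[3,4,5-trimethoxy-2-(3,4,5-trimethoxyphenoxy)phenoxy]benzene | COc1cc(OC)c(Oc2cc(OC)cc(OC)c2Oc2cc(OC)c(OC)c(Oc3cc(OC)c(OC)c(OC)c3Oc3cc(OC)c(OC)c(OC)c3)c2)c(OC)c1 | intermediate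
25 | pseudopentafuhalol D | Oc1cc(O)c(Oc2cc(O)cc(O)c2Oc2cc(O)c(O)c(Oc3cc(O)c(O)c(O)c3Oc3cc(O)c(O)c(O)c3)c2)c(O)c1 | target

**Step count and risks**

Total step count: 15. Longest linear sequence: 9 steps (steps 1 to 7, then 14 and 15).

Steps most likely to fail:

1. Step 5. The enolate oxygen at chain carbon 5 may acylate in place of chain carbon 6, closing a 4-hydroxy-2-pyrone, or the polyanion may be too deactivated at the ester carbonyl for any C–C closure. The fallback sets out from 1 and comes back to the route at 12; ring A is taken as a ready-made benzene ring and steps 1 to 7 are bypassed. Phenol 1 is methylated (MeI, K2CO3, DMF) to 2,4,6-trimethoxybenzaldehyde F1. Oxidation with mCPBA passes through 2,4,6-trimethoxyphenyl formate F2, and methanolysis (Et3N, MeOH) gives 2,4,6-trimethoxyphenol F3. Ullmann-type coupling of F3 (CuI, picolinic acid, K3PO4, DMSO, 90 °C) with purchased 2-bromo-4,6-dimethoxybenzaldehyde (COc1cc(Br)c(C=O)c(OC)c1), whose ortho-formyl group assists the coupling, should give 2,4-dimethoxy-6-(2,4,6-trimethoxyphenoxy)benzaldehyde F4. Dakin-type oxidation with mCPBA through 2,4-dimethoxy-6-(2,4,6-trimethoxyphenoxy)phenyl formate F5 and methanolysis then delivers 12.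

2. Step 14. Formation of the CuI-bound phenoxide and its substitution at the bromide may be too slow for the doubly ortho-substituted phenol and the electron-rich bromide, so that reduction of the bromide or oxidation of the phenol takes over. The fallback sets out from 23 and comes back at 24; it replaces substitution of a bromide by an oxidative Chan–Lam–Evans coupling of an unhindered boron reagent. Miyaura borylation of 23 (bis(pinacolato)diboron, PdCl2(dppf), dppf being 1,1'-bis(diphenylphosphino)ferrocene, KOAc, dioxane, 90 °C) should give 2-{3,4-dimethoxy-5-[3,4,5-trimethoxy-2-(3,4,5-trimethoxyphenoxy)phenoxy]phenyl}-4,4,5,5-tetramethyl-1,3,2-dioxaborolane F6. This is coupled with 12 (Cu(OAc)2, B(OH)3, 4 Å molecular sieves, MeCN, air, 70 °C) to give 24.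

3. Step 15. Cleavage of all thirteen methyl ethers may stop short as partly demethylated borate complexes precipitate, and the free polyphenol may oxidise in air during isolation. The fallback sets out from 24 and comes back at 25; direct isolation is replaced by a derivatise, purify and release sequence. The crude product of the BBr3 reaction is acetylated at once (Ac2O, pyridine, argon) to the tridecaacetate of pseudopentafuhalol D F7, which should be stable to air and to chromatography. Congeners that still carry methyl ethers are separated at this stage and returned to BBr3. Zemplén transesterification (catalytic NaOMe, degassed MeOH, then acidic ion-exchange resin) then releases 25.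

**Further compounds**

F1 | step 5 | 2,4,6-trimethoxybenzaldehyde | COc1cc(OC)c(C=O)c(OC)c1
F2 | step 5 | 2,4,6-trimethoxyphenyl formate | COc1cc(OC)c(OC=O)c(OC)c1
F3 | step 5 | 2,4,6-trimethoxyphenol | COc1cc(OC)c(O)c(OC)c1
F4 | step 5 | 2,4-dimethoxy-6-(2,4,6-trimethoxyphenoxy)benzaldehyde | COc1cc(OC)c(Oc2cc(OC)cc(OC)c2C=O)c(OC)c1
F5 | step 5 | 2,4-dimethoxy-6-(2,4,6-trimethoxyphenoxy)phenyl formate | COc1cc(OC)c(Oc2cc(OC)cc(OC)c2OC=O)c(OC)c1
F6 | step 14 | 2-{3,4-dimethoxy-5-[3,4,5-trimethoxy-2-(3,4,5-trimethoxyphenoxy)phenoxy]phenyl}-4,4,5,5-tetramethyl-1,3,2-dioxaborolane | COc1cc(B2OC(C)(C)C(C)(C)O2)cc(Oc2cc(OC)c(OC)c(OC)c2Oc2cc(OC)c(OC)c(OC)c2)c1OC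
F7 | step 15 | tridecaacetate of pseudopentafuhalol D | CC(=O)Oc1cc(OC(C)=O)c(Oc2cc(OC(C)=O)cc(OC(C)=O)c2Oc2cc(OC(C)=O)c(OC(C)=O)c(Oc3cc(OC(C)=O)c(OC(C)=O)c(OC(C)=O)c3Oc3cc(OC(C)=O)c(OC(C)=O)c(OC(C)=O)c3)c2)c(OC(C)=O)c1
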